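**Plan**
1. Retrosynthesis: cut the sulfate O–S bond, then the formyl C–C bond at C3', then C11–C1' (aryllithium plus C11 aldehyde, alkene by dehydration), then C9–C11 (methylenation and hydroboration of a C9 ketone), and last the two ring A bonds C1–C10 and C4–C5 together.
2. Enabling feature: ring A is a cyclohexane whose CH2-1 and CMe2-4 flank the fusion bond C5–C10. With helper oxygens at C2 and C6 it is the [4+2] adduct of 4-methyl-2-silyloxypenta-1,3-diene across one C(CH3)=CH unit of 2,6-dimethyl-1,4-benzoquinone; the other C(CH3)=CH unit is C8=C7 and the hindered carbonyl is C9.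
3. Forward order: ring B is bought as the quinone, ring A is annulated onto it (step 2), the helper oxygens leave as enol triflates, C9=O is homologated to the C11 aldehyde, and the arene is attached and elaborated last.
4. Stereochemistry: C10 from the chiral oxazaborolidinium catalyst; C5 by base equilibration to the trans-decalin; C8 by hydrogenation from the α face; the E-alkene by elimination away from quaternary C10.
5. O2' is sulfated selectively while the 4',5'-catechol is masked as a cyclic carbonate.

Key step: step 2

Remark on names: the decalin carries drimane numbering (ring A = C1–C5, C10; ring B = C5–C10; gem-dimethyl at C4, angular methyl at C10, exocyclic carbon C11); "11-nordrimane" is 4,4,8,10-tetramethyldecalin; primed locants belong to the arene (C1' bonded to C11); α is the face opposite the C10 methyl.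
Assumption: the target, drawn as the free hydrogen sulfate, is taken as the O2' sulfate monoester; it is handled as its salt and protonated only in the last work-up.
Assumption: the (R)-configured oxazaborolidinium ion is taken to expose the quinone face that leads to 10S, following the pre-transition-state model of this catalyst class; the (S) catalyst would be used otherwise, with no other change.

Step 1
Reactants: 1 4-methylpent-3-en-2-one (mesityl oxide)
Product: 3 4-methyl-2-(triisopropylsilyloxy)penta-1,3-diene, via lithium dienolate 2 (not isolated)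
Conditions: LiN(i-Pr)2, THF, −78 °C; then i-Pr3SiOTf, −78 → 0 °C
Reagents that add atoms: triisopropylsilyl trifluoromethanesulfonate, CC(C)[Si](OS(=O)(=O)C(F)(F)F)(C(C)C)C(C)C
Why: Kinetic deprotonation of the methyl ketone at its CH3 group gives the cross-conjugated dienolate, which is silylated on oxygen (silyl enol ether formation), the standard entry to 2-silyloxy-1,3-dienes from enones.

Step 2
Reactants: 3 4-methyl-2-(triisopropylsilyloxy)penta-1,3-diene; 4 2,6-dimethyl-1,4-benzoquinone
Product: 5 cis-fused 2-(triisopropylsilyloxy)-11-nordrima-2,7-diene-6,9-dione (5β-H,10β-CH3)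
Conditions: (R)-1-(2-methylphenyl)-3,3-diphenyltetrahydro-1H,3H-pyrrolo[1,2-c][1,3,2]oxazaborole (20 mol %), HN(SO2CF3)2 (20 mol %), CH2Cl2, −78 → −40 °C; then Et3N
Reagents that add atoms: none
Why: The protonated oxazaborolidine binds the more basic and less hindered C6 carbonyl of 4 (the one flanked by two CH groups), so that the nucleophilic CH2 terminus of silyl enol ether 3 attacks the methyl-bearing β-carbon (C10) and the silyloxyallyl cation and boron enolate so formed collapse between CMe2 (C4) and the α-carbon (C5): a strongly asynchronous Lewis acid-catalysed Diels–Alder reaction at the Mukaiyama–Michael end of the mechanistic range. The closest known reaction type is the enantioselective [4+2] addition of 2-(trialkylsilyloxy)buta-1,3-dienes to substituted 1,4-benzoquinones under this catalyst class, together with Lewis acid-promoted cycloadditions of 2-silyloxydienes that carry a fully substituted terminus to 2-methylcycloalkenones. Ring A closes as a six-membered carbocycle by suprafacial [4+2] addition across one quinone C=C (Michael addition, then 6-endo collapse of the enolate onto the allyl cation), which places H-5 and CH3-10 cis. C10 is set by the catalyst, which shields one face of the bound quinone, and C5 follows from the suprafacial addition and is corrected in step 3. The step needs regioselectivity (C1 to C10 and C4 to C5), secured by the matched polarity of catalyst-bound enone and silyl enol ether and reinforced because the other orientation would join two fully substituted carbons; the two quinone C=C bonds are related by the twofold axis, so only the face matters, and the adduct ene-dione is too hindered to react twice. The 2-silyloxy group also destabilises the transoid conformer of this 4,4-disubstituted diene, which makes the cisoid geometry needed for ring closure accessible.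

Step 3
Reactants: 5 cis-fused 2-(triisopropylsilyloxy)-11-nordrima-2,7-diene-6,9-dione
Product: 6 trans-fused 2-(triisopropylsilyloxy)-11-nordrima-2,7-diene-6,9-dione (5α-H,10β-CH3)
Conditions: DBU (0.2 equiv), toluene, rt
Reagents that add atoms: none
Why: H-5 is α to the C6 carbonyl and vinylogously acidified by the ene-dione, so catalytic amidine base should equilibrate C5 through the cross-conjugated dienolate to the trans-fused isomer (base epimerisation of an angular-methyl quinone Diels–Alder adduct), while quaternary C10 blocks aromatisation and the intact silyl enol ether blocks retro-Michael opening of ring A.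

Step 4
Reactants: 6 trans-fused 2-(triisopropylsilyloxy)-11-nordrima-2,7-diene-6,9-dione
Product: 8 trans-fused 11-nordrimane-2,6,9-trione (C8 epimers), via silyl enol ether dione 7 (not isolated)
Conditions: H2 (1 atm), Pd/C, EtOAc, rt; then 1 M HCl, THF, rt
Reagents that add atoms: none
Why: Catalytic hydrogenation should reduce the electron-poor ene-dione C7=C8 bond and leave the hindered trisubstituted silyl enol ether, which aqueous acid then hydrolyses to the C2 ketone; the C8 epimer mixture is irrelevant because C8 is trigonal again after step 6.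

Step 5
Reactants: 8 trans-fused 11-nordrimane-2,6,9-trione
Product: 10 9-oxo-11-nordrima-2,6-diene-2,6-diyl bis(trifluoromethanesulfonate), via dilithium bis-enolate 9 (not isolated)
Conditions: LiN(i-Pr)2 (2.1 equiv), THF, −78 °C; then PhNTf2, −78 → 0 °C
Reagents that add atoms: N-phenylbis(trifluoromethanesulfonimide), O=S(=O)(N(c1ccccc1)S(=O)(=O)C(F)(F)F)C(F)(F)F
Why: Kinetic enolisation should remove protons from the CH2 groups next to the C2 and C6 carbonyls in preference to the tertiary C8–H and C5–H, and O-triflation of the bis-enolate (enol triflate formation) tags both helper oxygens while the C9 ketone stays; a C1=C2 regioisomer of the ring A triflate would converge in step 9.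

Step 6
Reactants: 10 9-oxo-11-nordrima-2,6-diene-2,6-diyl bis(trifluoromethanesulfonate)
Product: 12 trans-fused 11-nordrima-2,7-dien-9-one (5α-H,10β-CH3), via deconjugated dienone 11 (not isolated)
Conditions: Pd(OAc)2 (5 mol %), PPh3, HCO2H, n-Bu3N, DMF, 60 °C; then DBU, rt
Reagents that add atoms: none
Why: Palladium-catalysed formate reduction of enol triflates replaces both C–OTf bonds by C–H, and base then moves the β,γ-unsaturated ketone into conjugation through the C8 dienolate (enone isomerisation), which removes both helper oxygens and restores the C7=C8 enone without touching C5.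

Step 7
Reactants: 12 trans-fused 11-nordrima-2,7-dien-9-one
Product: 13 drima-2,7,9(11)-triene (5α-H,10β-CH3)
Conditions: Ph3PCH3Br, KOtBu, toluene, 90 °C
Reagents that add atoms: methyltriphenylphosphonium bromide, C[P+](c1ccccc1)(c1ccccc1)c1ccccc1.[Br-]
Why: Wittig methylenation with the small unstabilised ylide is the standard way to convert hindered α-branched ketones and enones into exocyclic methylenes by 1,2-addition.

Step 8
Reactants: 13 drima-2,7,9(11)-triene
Product: 15 drima-2,7-dien-11-ol (9α-H), via alkylborane 14 (not isolated)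
Conditions: 9-BBN, THF, 60 °C; then NaOH, H2O2, 0 °C → rt
Reagents that add atoms: hydrogen peroxide, OO
Why: 9-BBN hydroborates the terminal 1,1-disubstituted alkene much faster than the trisubstituted and the ring cis-disubstituted ones, puts boron on C11 and should deliver hydrogen to C9 from the α face opposite the axial C10 methyl (anti-Markovnikov hydroboration–oxidation); the C9 centre is lost again in step 14.

Step 9
Reactants: 15 drima-2,7-dien-11-ol
Product: 16 8-epi-driman-11-ol (5α-H,8β-CH3,9α-H,10β-CH3)
Conditions: H2 (3 atm), PtO2, EtOAc, rt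
Reagents that add atoms: none
Why: Catalytic hydrogenation saturates both ring alkenes, and hydrogen is expected to add to C7=C8 from the α face, away from the axial C10 methyl that is 1,3 to C8, which sets the axial 8β-methyl group (8S).

Step 10
Reactants: 16 8-epi-driman-11-ol
Product: 17 8-epi-driman-11-al
Conditions: Dess–Martin periodinane, NaHCO3, CH2Cl2, 0 °C → rt
Reagents that add atoms: none
Why: Dess–Martin oxidation converts the hindered primary alcohol into the aldehyde under buffered conditions that cannot touch C8; any equilibration at C9 is without consequence.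

Step 11
Reactants: 18 benzene-1,2,4-triol
Product: 19 1,2,4-tris(methoxymethoxy)benzene
Conditions: MOMCl, i-Pr2NEt, CH2Cl2, 0 °C → rt, under argon
Reagents that add atoms: chloromethyl methyl ether, COCCl
Why: O-Alkylation of the three phenols gives the tris(MOM) ether (acetal protection), whose groups later direct both lithiations.

Step 12
Reactants: 19 1,2,4-tris(methoxymethoxy)benzene
Product: 20 1-bromo-2,4,5-tris(methoxymethoxy)benzene
Conditions: NBS, MeCN, 0 °C
Reagents that add atoms: N-bromosuccinimide, BrN1C(=O)CCC1=O
Why: Electrophilic aromatic bromination should occur at C5, which is para to the 2-oxygen and ortho to the 4-oxygen and is the only unhindered doubly activated position.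

Step 13
Reactants: 20 1-bromo-2,4,5-tris(methoxymethoxy)benzene; 17 8-epi-driman-11-al
Product: 22 11-[2,4,5-tris(methoxymethoxy)phenyl]-8-epi-driman-11-ol (C11 epimers), via aryllithium 21 (not isolated)
Conditions: n-BuLi, THF, −78 °C; then 17, −78 → −40 °C; then H2O
Reagents that add atoms: none
Why: Bromine–lithium exchange gives the ortho-alkoxy-stabilised aryllithium, which adds to the hindered aldehyde (1,2-addition of an organolithium); the carbinol centre forms as a mixture and is removed in step 14.

Step 14
Reactants: 22 11-[2,4,5-tris(methoxymethoxy)phenyl]-8-epi-driman-11-ol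
Product: 23 (E)-11-[2,4,5-tris(methoxymethoxy)phenyl]-8-epi-drim-9(11)-ene
Conditions: methyl N-(triethylammoniosulfonyl)carbamate (Burgess reagent), toluene, 70 °C
Reagents that add atoms: none
Why: The electron-rich secondary benzylic alcohol has a single β-hydrogen (H-9), so dehydration through its sulfamate (Burgess elimination) can only give the C9=C11 styrene, and the aryl group should settle on the C8 side, away from quaternary C10 (E).

Step 15
Reactants: 23 (E)-11-[2,4,5-tris(methoxymethoxy)phenyl]-8-epi-drim-9(11)-ene
Product: 25 (E)-11-[3-formyl-2,4,5-tris(methoxymethoxy)phenyl]-8-epi-drim-9(11)-ene, via aryllithium 24 (not isolated)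
Conditions: n-BuLi, TMEDA, THF, −78 → −20 °C; then DMF; then H2O
Reagents that add atoms: N,N-dimethylformamide, CN(C)C=O
Why: The proton at C3' lies between two MOM ethers and is removed selectively (directed ortho-metalation), and the aryllithium is formylated by DMF.

Step 16
Reactants: 25 (E)-11-[3-formyl-2,4,5-tris(methoxymethoxy)phenyl]-8-epi-drim-9(11)-ene
Product: 27 (E)-11-(3-formyl-2,4,5-trihydroxyphenyl)-8-epi-drim-9(11)-ene, via tris-silyl ether 26 (not isolated)
Conditions: Me3SiOTf, 2,2'-bipyridyl, CH2Cl2, 0 °C → rt; then H2O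
Reagents that add atoms: none
Why: Silyl triflate buffered by 2,2'-bipyridyl converts aryl MOM ethers into aryl silyl ethers that hydrolyse on aqueous work-up (non-protic MOM cleavage), which avoids acid-induced cyclisation of the phenol onto the trisubstituted alkene.

Step 17
Reactants: 27 (E)-11-(3-formyl-2,4,5-trihydroxyphenyl)-8-epi-drim-9(11)-ene
Product: 30 2-formyl-3,4-dihydroxy-6-{(E)-[(5S,8S,10S)-4,4,8,10-tetramethyldecalin-9-ylidene]methyl}phenyl hydrogen sulfate (target), via cyclic carbonate 28 (not isolated), via carbonate sulfate 29 (not isolated)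
Conditions: 1,1'-carbonyldiimidazole (1.05 equiv), THF, 0 °C → rt; then SO3·pyridine, pyridine, 40 °C; then NaHCO3, H2O/MeOH, rt; then sulfonic acid ion-exchange resin (H+ form), 0 °C
Reagents that add atoms: sulfur trioxide–pyridine complex, O=S(=O)([O-])[n+]1ccccc1
Why: Only the vicinal 4',5'-diol can close a five-membered cyclic carbonate with carbonyldiimidazole, which leaves O2' as the single free hydroxyl for O-sulfation; mild aqueous base, to which aryl sulfates are stable, then cleaves the aryl carbonate, and cold ion exchange gives the hydrogen sulfate.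

**Compound list**
1 | 4-methylpent-3-en-2-one | CC(=O)C=C(C)C | starting material
2 | lithium 4-methylpenta-1,3-dien-2-olate | [Li+].[O-]C(=C)C=C(C)C | intermediate
3 | 4-methyl-2-(triisopropylsilyloxy)penta-1,3-diene | C=C(O[Si](C(C)C)(C(C)C)C(C)C)C=C(C)C | intermediate
4 | 2,6-dimethyl-1,4-benzoquinone | CC1=CC(=O)C=C(C)C1=O | starting material
5 | cis-fused 2-(triisopropylsilyloxy)-11-nordrima-2,7-diene-6,9-dione (5β-H, 10β-CH3) | CC1=CC(=O)[C@@H]2C(C)(C)C=C(O[Si](C(C)C)(C(C)C)C(C)C)C[C@]2(C)C1=O | intermediate
6 | trans-fused 2-(triisopropylsilyloxy)-11-nordrima-2,7-diene-6,9-dione (5α-H, 10β-CH3) | CC1=CC(=O)[C@H]2C(C)(C)C=C(O[Si](C(C)C)(C(C)C)C(C)C)C[C@]2(C)C1=O | intermediate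
7 | trans-fused 2-(triisopropylsilyloxy)-11-nordrim-2-ene-6,9-dione (C8 epimers) | CC1CC(=O)[C@H]2C(C)(C)C=C(O[Si](C(C)C)(C(C)C)C(C)C)C[C@]2(C)C1=O | intermediate
8 | trans-fused 11-nordrimane-2,6,9-trione (C8 epimers) | CC1CC(=O)[C@H]2C(C)(C)CC(=O)C[C@]2(C)C1=O | intermediate
9 | dilithium 9-oxo-11-nordrima-2,6-diene-2,6-diolate (C8 epimers) | [Li+].[Li+].CC1C=C([O-])[C@H]2C(C)(C)C=C([O-])C[C@]2(C)C1=O | intermediate
10 | 9-oxo-11-nordrima-2,6-diene-2,6-diyl bis(trifluoromethanesulfonate) (C8 epimers) | CC1C=C(OS(=O)(=O)C(F)(F)F)[C@H]2C(C)(C)C=C(OS(=O)(=O)C(F)(F)F)C[C@]2(C)C1=O | intermediate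
11 | trans-fused 11-nordrima-2,6-dien-9-one (C8 epimers) | CC1C=C[C@H]2C(C)(C)C=CC[C@]2(C)C1=O | intermediate
12 | trans-fused 11-nordrima-2,7-dien-9-one (5α-H, 10β-CH3) | CC1=CC[C@H]2C(C)(C)C=CC[C@]2(C)C1=O | intermediate
13 | drima-2,7,9(11)-triene (5α-H, 10β-CH3) | CC1=CC[C@H]2C(C)(C)C=CC[C@]2(C)C1=C | intermediate
14 | 9-(drima-2,7-dien-11-yl)-9-borabicyclo[3.3.1]nonane (9α-H) | CC1=CC[C@H]2C(C)(C)C=CC[C@]2(C)[C@H]1CB1C2CCCC1CCC2 | intermediate
15 | drima-2,7-dien-11-ol (5α-H, 9α-H, 10β-CH3) | CC1=CC[C@H]2C(C)(C)C=CC[C@]2(C)[C@H]1CO | intermediate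
16 | 8-epi-driman-11-ol (5α-H, 8β-CH3, 9α-H, 10β-CH3) | C[C@H]1CC[C@H]2C(C)(C)CCC[C@]2(C)[C@H]1CO | intermediate
17 | 8-epi-driman-11-al (5α-H, 8β-CH3, 9α-H, 10β-CH3) | C[C@H]1CC[C@H]2C(C)(C)CCC[C@]2(C)[C@H]1C=O | intermediate
18 | benzene-1,2,4-triol | Oc1ccc(O)c(O)c1 | starting material
19 | 1,2,4-tris(methoxymethoxy)benzene | COCOc1ccc(OCOC)c(OCOC)c1 | intermediate
20 | 1-bromo-2,4,5-tris(methoxymethoxy)benzene | COCOc1cc(OCOC)c(OCOC)cc1Br | intermediate
21 | [2,4,5-tris(methoxymethoxy)phenyl]lithium | COCOc1cc(OCOC)c(OCOC)cc1[Li] | intermediate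
22 | 11-[2,4,5-tris(methoxymethoxy)phenyl]-8-epi-driman-11-ol (C11 epimers) | C[C@H]1CC[C@H]2C(C)(C)CCC[C@]2(C)[C@H]1C(O)c1cc(OCOC)c(OCOC)cc1OCOC | intermediate
23 | (E)-11-[2,4,5-tris(methoxymethoxy)phenyl]-8-epi-drim-9(11)-ene | C[C@H]1CC[C@H]2C(C)(C)CCC[C@]2(C)/C1=C/c1cc(OCOC)c(OCOC)cc1OCOC | intermediate
24 | 3'-lithio derivative of 23 | C[C@H]1CC[C@H]2C(C)(C)CCC[C@]2(C)/C1=C/c1cc(OCOC)c(OCOC)c([Li])c1OCOC | intermediate
25 | (E)-11-[3-formyl-2,4,5-tris(methoxymethoxy)phenyl]-8-epi-drim-9(11)-ene | C[C@H]1CC[C@H]2C(C)(C)CCC[C@]2(C)/C1=C/c1cc(OCOC)c(OCOC)c(C=O)c1OCOC | intermediate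
26 | (E)-11-[3-formyl-2,4,5-tris(trimethylsilyloxy)phenyl]-8-epi-drim-9(11)-ene | C[C@H]1CC[C@H]2C(C)(C)CCC[C@]2(C)/C1=C/c1cc(O[Si](C)(C)C)c(O[Si](C)(C)C)c(C=O)c1O[Si](C)(C)C | intermediate
27 | (E)-11-(3-formyl-2,4,5-trihydroxyphenyl)-8-epi-drim-9(11)-ene | C[C@H]1CC[C@H]2C(C)(C)CCC[C@]2(C)/C1=C/c1cc(O)c(O)c(C=O)c1O | intermediate
28 | 4',5'-cyclic carbonate of 27 | C[C@H]1CC[C@H]2C(C)(C)CCC[C@]2(C)/C1=C/c1cc3OC(=O)Oc3c(C=O)c1O | intermediate
29 | 4',5'-cyclic carbonate 2'-O-sulfate (formed as the pyridinium salt, drawn as the acid) | C[C@H]1CC[C@H]2C(C)(C)CCC[C@]2(C)/C1=C/c1cc3OC(=O)Oc3c(C=O)c1OS(=O)(=O)O | intermediate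
30 | 2-formyl-3,4-dihydroxy-6-{(E)-[(5S,8S,10S)-4,4,8,10-tetramethyldecalin-9-ylidene]methyl}phenyl hydrogen sulfate | C[C@H]1CC[C@H]2C(C)(C)CCC[C@]2(C)/C1=C/c1cc(O)c(O)c(C=O)c1OS(=O)(=O)O | target

**Step count and risks**
Total steps: 17. Longest linear sequence: 15 (steps 1–10 and 13–17); the arene branch (steps 11–12) joins at step 13.

Step 2. What may go wrong: ring closure at the fully substituted diene terminus may be slow or incomplete, so that the reaction stops at the open-chain Michael stage, and facial control may be lost if the first bond forms outside the organised catalyst complex. Fallback, setting out from 3 and 4 and returning at 8: the annulation is divided into two known operations. The same protonated oxazaborolidine is used only for the Mukaiyama–Michael addition of 3 to 4, which forms C1–C10 and sets C10. Dilute acid work-up removes the silyl group and gives the open-chain ene-dione (S)-2,6-dimethyl-2-(4-methyl-2-oxopent-3-en-1-yl)cyclohex-5-ene-1,4-dione F1. Cs2CO3 in MeCN then closes ring A by reversible intramolecular Michael addition of the C5 enolate to the β,β-dimethyl enone; this forms C4–C5 and should settle on the trans-fused 11-nordrim-7-ene-2,6,9-trione F2. Hydrogenation (H2, Pd/C, EtOAc) gives 8.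

Step 3. What may go wrong: the equilibration at C5 may not lie far enough on the trans side, because the trans isomer carries the 1,3-diaxial pair of the axial C4 methyl and the C10 methyl. Fallback, setting out from 5 and returning at 12: C5 is made trigonal and then set by hydrogenation instead of by equilibration. KN(SiMe3)2 and PhNTf2 convert 5 into the dienyl triflate 9-oxo-2-(triisopropylsilyloxy)-11-nordrima-2,5,7-trien-6-yl trifluoromethanesulfonate F3. Hydrogenation over PtO2 should saturate C5=C6 and C7=C8 from the α face, anti to the C10 methyl, with hydrogenolysis of the C–OTf bond, to give trans-fused 2-(triisopropylsilyloxy)-11-nordrim-2-en-9-one F4. Aqueous HCl gives trans-fused 11-nordrimane-2,9-dione F5. Kinetic enolisation of the unhindered C2 ketone (LiN(i-Pr)2, 1 equiv, then PhNTf2) gives 9-oxo-11-nordrim-2-en-2-yl trifluoromethanesulfonate F6, and Pd(OAc)2/PPh3/HCO2H/n-Bu3N reduction gives trans-fused 11-nordrim-2-en-9-one F7. Me3SiOTf/Et3N then gives 9-(trimethylsilyloxy)-11-nordrima-2,8-diene F8, which Pd(OAc)2 under O2 in DMSO (Saegusa–Ito dehydrogenation) converts into 12.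

Step 9. What may go wrong: poor facial selectivity at C8 (hydroxyl-assisted adsorption could deliver hydrogen to the β face), or migration of the C7=C8 bond to the unreactive tetrasubstituted C8=C9 position. Fallback, setting out from 12 and returning at 16: hydroxyl-directed homogeneous hydrogenation of the tetrasubstituted isomer. Hydrogenation of 12 (H2, Pd/C) gives trans-fused 11-nordriman-9-one F9. KN(SiMe3)2 and PhNTf2 give 11-nordrim-8-en-9-yl trifluoromethanesulfonate F10, the only possible enol triflate. Stille coupling with Bu3SnCH2OH (Pd(PPh3)4, LiCl, dioxane, 100 °C) gives drim-8-en-11-ol F11. [Ir(cod)(PCy3)(py)]PF6 under H2 in CH2Cl2 should then add hydrogen cis across C8=C9 under guidance of the primary hydroxyl, from the α face left open by the C10 methyl, to give 16.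

**Further compounds**
F1 | step 2 | (S)-2,6-dimethyl-2-(4-methyl-2-oxopent-3-en-1-yl)cyclohex-5-ene-1,4-dione | CC1=CC(=O)C[C@](C)(CC(=O)C=C(C)C)C1=O
F2 | step 2 | trans-fused 11-nordrim-7-ene-2,6,9-trione | CC1=CC(=O)[C@H]2C(C)(C)CC(=O)C[C@]2(C)C1=O
F3 | step 3 | 9-oxo-2-(triisopropylsilyloxy)-11-nordrima-2,5,7-trien-6-yl trifluoromethanesulfonate | CC1=CC(OS(=O)(=O)C(F)(F)F)=C2C(C)(C)C=C(O[Si](C(C)C)(C(C)C)C(C)C)C[C@]2(C)C1=O
F4 | step 3 | trans-fused 2-(triisopropylsilyloxy)-11-nordrim-2-en-9-one (C8 epimers) | CC1CC[C@H]2C(C)(C)C=C(O[Si](C(C)C)(C(C)C)C(C)C)C[C@]2(C)C1=O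
F5 | step 3 | trans-fused 11-nordrimane-2,9-dione (C8 epimers) | CC1CC[C@H]2C(C)(C)CC(=O)C[C@]2(C)C1=O
F6 | step 3 | 9-oxo-11-nordrim-2-en-2-yl trifluoromethanesulfonate (C8 epimers) | CC1CC[C@H]2C(C)(C)C=C(OS(=O)(=O)C(F)(F)F)C[C@]2(C)C1=O
F7 | step 3 | trans-fused 11-nordrim-2-en-9-one (C8 epimers) | CC1CC[C@H]2C(C)(C)C=CC[C@]2(C)C1=O
F8 | step 3 | 9-(trimethylsilyloxy)-11-nordrima-2,8-diene | CC=1CC[C@H]2C(C)(C)C=CC[C@]2(C)C=1O[Si](C)(C)C
F9 | step 9 | trans-fused 11-nordriman-9-one (C8 epimers) | CC1CC[C@H]2C(C)(C)CCC[C@]2(C)C1=O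
F10 | step 9 | 11-nordrim-8-en-9-yl trifluoromethanesulfonate | CC=1CC[C@H]2C(C)(C)CCC[C@]2(C)C=1OS(=O)(=O)C(F)(F)F
F11 | step 9 | drim-8-en-11-ol | CC=1CC[C@H]2C(C)(C)CCC[C@]2(C)C=1CO
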